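A direct plan would build the upper unit from an Evans syn-glycolate aldol with 4-(benzyloxy)benzaldehyde, carried on as the β-hydroxy Weinreb amide A1. Its benzylic hydroxyl would be O-arylated with 1-bromo-3,5-bis(benzyloxy)benzene A2 under palladium catalysis, and reduction would give the α-benzyloxy-β-aryloxy aldehyde A3. A Lewis acid would then close ring C by Friedel–Crafts attack on the aldehyde and trap the flavan-4-yl cation with 5,7,3',4',5'-penta-O-benzyl-epigallocatechin A4 at C8; hydrogenolysis of the nonabenzyl dimer A5 would end it. Its weakest steps would be: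
- the palladium-catalysed etherification of a secondary benzylic β-hydroxy amide, where hot carbonate would invite retro-aldol cleavage and β-hydride elimination;
- the handling of A3, which could epimerise at the α-carbon and lose the phenoxide by β-elimination;
- the tandem Friedel–Crafts bis-arylation, where A4 in excess could attack the aldehyde before ring closure, and C8 versus C6 and the C4 face would rest on substrate bias alone.

The route cuts ring C of the upper unit across C3–C4 and O1–C2. C4 lies between two 2,4,6-trioxygenated rings (A and D) with O1 ortho to it on ring A, so a C4 carbinol that already carries the epigallocatechin unit ionises to an o-quinone methide. Its annulation with the enamine of benzyloxyacetaldehyde forms the C3–C4 bond, sets C3 and C4 (3,4-trans) and closes ring C as a lactol in one catalytic operation. The C4–C8 bond is made earlier from an 8-bromide, which fixes C8 over C6; no aryl ether is cross-coupled, no β-aryloxy aldehyde occurs, and C2 is set last by chelate-controlled reduction and SN2 closure.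

Key step: step 4

Assumption: the salicylaldehyde of step 3 and the aryl Grignard solution of step 6 are treated as purchasable; the aldehyde is otherwise one benzylation away from 2,4,6-trihydroxybenzaldehyde.

**Step 1**
Reactants: 1 (−)-epigallocatechin
Product: 3 (2R,3R)-3,5,7-tris(benzyloxy)-2-[3,4,5-tris(benzyloxy)phenyl]chromane (hexa-O-benzyl-epigallocatechin), via 5,7,3',4',5'-penta-O-benzyl-epigallocatechin 2 (not isolated)
Conditions: BnBr (excess), K2CO3, DMF, 0 °C → rt; then NaH, n-Bu4NI (cat.), 0 °C → rt, argon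
Reagents that add atoms: benzyl bromide, BrCc1ccccc1
Why: Williamson etherification, first of the five phenols with carbonate and then, once no phenoxide is left that could open the pyran ring, of the 3-alkoxide with NaH, so that C2 and C3 stay untouched.

**Step 2**
Reactants: 3 hexa-O-benzyl-epigallocatechin
Product: 4 (2R,3R)-3,5,7-tris(benzyloxy)-8-bromo-2-[3,4,5-tris(benzyloxy)phenyl]chromane
Conditions: NBS (1.0 equiv), CH2Cl2, −78 → 0 °C, dark
Reagents that add atoms: N-bromosuccinimide, O=C1CCC(=O)N1Br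
Why: Electrophilic aromatic bromination of the phloroglucinol-type ring D, which is far more electron-rich than the tris(benzyloxy)phenyl ring and should react at C8, next to the ring oxygen, in preference to C6 between two benzyloxy groups, as is usual for 5,7-di-O-benzyl flavans.

**Step 3**
Reactants: 4 8-bromo-hexa-O-benzyl-epigallocatechin; 5 2,4-bis(benzyloxy)-6-hydroxybenzaldehyde
Product: 8 [2,4-bis(benzyloxy)-6-hydroxyphenyl](hexa-O-benzyl-epigallocatechin-8-yl)methanol (both carbinol epimers), via 8-lithio-hexa-O-benzyl-epigallocatechin 6 (not isolated), via sodium 3,5-bis(benzyloxy)-2-formylphenoxide 7 (not isolated)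
Conditions: 4, n-BuLi, THF, −78 °C; cannulated into 7 (from 5, NaH, THF, 0 °C) at −78 °C, then → 0 °C; aq. NH4Cl; crude product kept cold and off silica
Reagents that add atoms: none
Why: Bromine–lithium exchange and 1,2-addition of the aryllithium to the aldehyde, whose phenol is masked as the sodium phenoxide so that no aryllithium is lost to protonation; the carbinol centre forms as a mixture, which does not matter because step 4 planarises it.

**Step 4**
Reactants: 8 diarylcarbinol; 9 benzyloxyacetaldehyde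
Product: 11 (3R,4R)-3,5,7-tris(benzyloxy)-4-(hexa-O-benzyl-epigallocatechin-8-yl)chroman-2-ol (3,4-trans; both C2 anomers), via o-quinone methide 10 (not isolated)
Conditions: (S)-α,α-diphenylprolinol trimethylsilyl ether (20 mol %), 4-nitrobenzoic acid (20 mol %), 9 (3 equiv), CH2Cl2, 0 °C → rt
Reagents that add atoms: none
Why: Under the acid co-catalyst, carbinol 8 loses water to o-quinone methide 10 (its protonated form is a diarylmethyl cation stabilised by two 2,4,6-trioxygenated rings), the enamine of 9 with the prolinol silyl ether attacks the methide carbon C4 through its α-carbon (C3–C4 bond), and hydrolysis of the iminium is followed by addition of the ring A phenol to the aldehyde carbon (O1–C2 bond). The closest known reaction types are the amine-catalysed Michael addition–hemiacetalisation of aldehydes with o-quinone methides generated in situ and the enamine-mediated SN1-type α-alkylation of aldehydes with diarylmethyl cations. Ring C closes in a formal hetero-[4+2] annulation, stepwise, with the C–C bond first and a 6-exo-trig hemiacetalisation second. C3 is set by the catalyst, whose diphenyl(trimethylsilyloxy)methyl group shields one face of the anti-enamine, so that the (S)-catalyst is expected to give 3R; C4 is set by the relative topicity of the addition, which in such annulations leads to the 3,4-trans lactol, also the more stable isomer, while C2 stays an anomeric mixture that step 5 removes. The step needs the enamine to be alkylated faster than 9 undergoes self-aldol reaction and needs catalyst control to override the lower unit, which the easy ionisation of 8, the excess of 9 and the four bonds that separate C4 from the nearest stereocentre of the lower unit should secure.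

**Step 5**
Reactants: 11 lactol
Product: 12 (3R,4R)-3,5,7-tris(benzyloxy)-4-(hexa-O-benzyl-epigallocatechin-8-yl)chroman-2-one
Conditions: (n-Pr)4N[RuO4] (5 mol %), N-methylmorpholine N-oxide, 4 Å molecular sieves, CH2Cl2, rt
Reagents that add atoms: none
Why: Perruthenate-catalysed oxidation of the lactol, the only free hydroxyl in the molecule, to the lactone, which merges both anomers into one compound and leaves the trans C3/C4 pair (the more stable arrangement of a 3,4-disubstituted dihydrocoumarin) as set.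

**Step 6**
Reactants: 12 lactone; 13 4-(benzyloxy)phenylmagnesium bromide
Product: 15 (2R,3R)-2-(benzyloxy)-1-[4-(benzyloxy)phenyl]-3-[2,4-bis(benzyloxy)-6-hydroxyphenyl]-3-(hexa-O-benzyl-epigallocatechin-8-yl)propan-1-one, via Weinreb amide 14 (not isolated)
Conditions: MeONHMe·HCl (1.5 equiv), i-PrMgCl (3.0 equiv), THF, −20 °C; then 13 (2.5 equiv), 0 °C → rt; aq. NH4Cl; used without delay
Reagents that add atoms: none
Why: Aminolysis of the aryl ester lactone by the magnesium amide gives the Weinreb amide with ring A as its magnesium phenoxide, and Grignard addition then stops at the ketone because the chelated tetrahedral intermediate survives until work-up; C3 and C4 are not involved.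

**Step 7**
Reactants: 15 ketone
Product: 16 (1S,2R,3R)-2-(benzyloxy)-1-[4-(benzyloxy)phenyl]-3-[2,4-bis(benzyloxy)-6-hydroxyphenyl]-3-(hexa-O-benzyl-epigallocatechin-8-yl)propan-1-ol
Conditions: Zn(BH4)2, Et2O/THF, −40 → 0 °C; aq. NH4Cl
Reagents that add atoms: none
Why: Cram-chelate-controlled reduction of the α-benzyloxy ketone, in which zinc bridges the carbonyl and ether oxygens and hydride enters from the side of the C–H bond of the α-carbon, away from the bulky diarylmethyl group, to give the anti (1S) alcohol.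

**Step 8**
Reactants: 16 anti-alcohol
Product: 17 (2R,3R,4R)-3,5,7-tris(benzyloxy)-2-[4-(benzyloxy)phenyl]-4-(hexa-O-benzyl-epigallocatechin-8-yl)chromane (deca-O-benzyl-epiafzelechin-(4β→8)-epigallocatechin)
Conditions: PPh3, diisopropyl azodicarboxylate, toluene/THF, 0 °C → rt
Reagents that add atoms: none
Why: Intramolecular Mitsunobu etherification (6-exo-tet), in which the ring A phenol, the only free phenol, displaces the activated oxygen of the only free alcohol with inversion and so turns the 1S carbinol into the 2R centre of a 2,3-cis flavan.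

**Step 9**
Reactants: 17 deca-O-benzyl dimer
Product: 18 epiafzelechin-(4β→8)-epigallocatechin (CNP0290824.1)
Conditions: H2 (1 atm), Pd(OH)2/C, THF/MeOH/H2O, rt
Reagents that add atoms: none
Why: Hydrogenolysis of all ten benzyl ethers under neutral conditions, which in benzylated flavan-3-ol dimers should spare the cyclic benzylic C2–O1 bonds, the C4–C8 bond and all five stereocentres.

**Compound list**
1 | (−)-epigallocatechin, (2R,3R) | Oc1cc(O)c2c(c1)O[C@H](c1cc(O)c(O)c(O)c1)[C@H](O)C2 | starting material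
2 | (2R,3R)-5,7-bis(benzyloxy)-2-[3,4,5-tris(benzyloxy)phenyl]chroman-3-ol | c1c(OCc3ccccc3)cc(OCc3ccccc3)c2c1O[C@H](c1cc(OCc3ccccc3)c(OCc3ccccc3)c(OCc3ccccc3)c1)[C@H](O)C2 | intermediate (not isolated)
3 | (2R,3R)-3,5,7-tris(benzyloxy)-2-[3,4,5-tris(benzyloxy)phenyl]chromane | c1c(OCc3ccccc3)cc(OCc3ccccc3)c2c1O[C@H](c1cc(OCc3ccccc3)c(OCc3ccccc3)c(OCc3ccccc3)c1)[C@H](OCc1ccccc1)C2 | intermediate
4 | (2R,3R)-3,5,7-tris(benzyloxy)-8-bromo-2-[3,4,5-tris(benzyloxy)phenyl]chromane | Brc1c(OCc3ccccc3)cc(OCc3ccccc3)c2c1O[C@H](c1cc(OCc3ccccc3)c(OCc3ccccc3)c(OCc3ccccc3)c1)[C@H](OCc1ccccc1)C2 | intermediate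
5 | 2,4-bis(benzyloxy)-6-hydroxybenzaldehyde | O=Cc1c(O)cc(OCc2ccccc2)cc1OCc1ccccc1 | starting material
6 | 8-lithio derivative of 3 | [Li]c1c(OCc3ccccc3)cc(OCc3ccccc3)c2c1O[C@H](c1cc(OCc3ccccc3)c(OCc3ccccc3)c(OCc3ccccc3)c1)[C@H](OCc1ccccc1)C2 | intermediate (not isolated)
7 | sodium 3,5-bis(benzyloxy)-2-formylphenoxide | [Na+].[O-]c1cc(OCc2ccccc2)cc(OCc2ccccc2)c1C=O | intermediate (not isolated)
8 | [2,4-bis(benzyloxy)-6-hydroxyphenyl][(2R,3R)-3,5,7-tris(benzyloxy)-2-(3,4,5-tris(benzyloxy)phenyl)chroman-8-yl]methanol, both carbinol epimers | OC(c1c(O)cc(OCc2ccccc2)cc1OCc1ccccc1)c1c(OCc3ccccc3)cc(OCc3ccccc3)c2c1O[C@H](c1cc(OCc3ccccc3)c(OCc3ccccc3)c(OCc3ccccc3)c1)[C@H](OCc1ccccc1)C2 | intermediate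
9 | benzyloxyacetaldehyde | O=CCOCc1ccccc1 | starting material
10 | 3,5-bis(benzyloxy)-6-[(hexa-O-benzyl-epigallocatechin-8-yl)methylidene]cyclohexa-2,4-dien-1-one (o-quinone methide) | O=C1C=C(OCc2ccccc2)C=C(OCc2ccccc2)C1=Cc1c(OCc3ccccc3)cc(OCc3ccccc3)c2c1O[C@H](c1cc(OCc3ccccc3)c(OCc3ccccc3)c(OCc3ccccc3)c1)[C@H](OCc1ccccc1)C2 | intermediate (not isolated)
11 | (3R,4R)-3,5,7-tris(benzyloxy)-4-[(2R,3R)-3,5,7-tris(benzyloxy)-2-(3,4,5-tris(benzyloxy)phenyl)chroman-8-yl]chroman-2-ol, 3,4-trans, both C2 anomers | OC1Oc2cc(OCc3ccccc3)cc(OCc3ccccc3)c2[C@H](c4c(OCc5ccccc5)cc(OCc5ccccc5)c6c4O[C@H](c4cc(OCc5ccccc5)c(OCc5ccccc5)c(OCc5ccccc5)c4)[C@H](OCc4ccccc4)C6)[C@H]1OCc1ccccc1 | intermediate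
12 | (3R,4R)-3,5,7-tris(benzyloxy)-4-[(2R,3R)-3,5,7-tris(benzyloxy)-2-(3,4,5-tris(benzyloxy)phenyl)chroman-8-yl]chroman-2-one | O=C1Oc2cc(OCc3ccccc3)cc(OCc3ccccc3)c2[C@H](c4c(OCc5ccccc5)cc(OCc5ccccc5)c6c4O[C@H](c4cc(OCc5ccccc5)c(OCc5ccccc5)c(OCc5ccccc5)c4)[C@H](OCc4ccccc4)C6)[C@H]1OCc1ccccc1 | intermediate
13 | 4-(benzyloxy)phenylmagnesium bromide | Br[Mg]c1ccc(OCc2ccccc2)cc1 | starting material
14 | (2R,3R)-2-(benzyloxy)-3-[2,4-bis(benzyloxy)-6-hydroxyphenyl]-N-methoxy-N-methyl-3-(hexa-O-benzyl-epigallocatechin-8-yl)propanamide | CON(C)C(=O)[C@H](OCc1ccccc1)[C@@H](c4c(OCc5ccccc5)cc(OCc5ccccc5)c6c4O[C@H](c4cc(OCc5ccccc5)c(OCc5ccccc5)c(OCc5ccccc5)c4)[C@H](OCc4ccccc4)C6)c1c(O)cc(OCc2ccccc2)cc1OCc1ccccc1 | intermediate (not isolated)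
15 | (2R,3R)-2-(benzyloxy)-1-[4-(benzyloxy)phenyl]-3-[2,4-bis(benzyloxy)-6-hydroxyphenyl]-3-(hexa-O-benzyl-epigallocatechin-8-yl)propan-1-one | O=C(c1ccc(OCc2ccccc2)cc1)[C@H](OCc1ccccc1)[C@@H](c4c(OCc5ccccc5)cc(OCc5ccccc5)c6c4O[C@H](c4cc(OCc5ccccc5)c(OCc5ccccc5)c(OCc5ccccc5)c4)[C@H](OCc4ccccc4)C6)c1c(O)cc(OCc2ccccc2)cc1OCc1ccccc1 | intermediate
16 | (1S,2R,3R)-2-(benzyloxy)-1-[4-(benzyloxy)phenyl]-3-[2,4-bis(benzyloxy)-6-hydroxyphenyl]-3-(hexa-O-benzyl-epigallocatechin-8-yl)propan-1-ol | O[C@@H](c1ccc(OCc2ccccc2)cc1)[C@H](OCc1ccccc1)[C@@H](c4c(OCc5ccccc5)cc(OCc5ccccc5)c6c4O[C@H](c4cc(OCc5ccccc5)c(OCc5ccccc5)c(OCc5ccccc5)c4)[C@H](OCc4ccccc4)C6)c1c(O)cc(OCc2ccccc2)cc1OCc1ccccc1 | intermediate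
17 | deca-O-benzyl-epiafzelechin-(4β→8)-epigallocatechin (upper unit 2R,3R,4R; lower unit 2R,3R) | c1ccccc1COc1ccc(cc1)[C@H]1Oc2cc(OCc3ccccc3)cc(OCc3ccccc3)c2[C@H](c4c(OCc5ccccc5)cc(OCc5ccccc5)c6c4O[C@H](c4cc(OCc5ccccc5)c(OCc5ccccc5)c(OCc5ccccc5)c4)[C@H](OCc4ccccc4)C6)[C@H]1OCc1ccccc1 | intermediate
18 | epiafzelechin-(4β→8)-epigallocatechin (CNP0290824.1) | Oc1ccc([C@H]2Oc3cc(O)cc(O)c3[C@H](c3c(O)cc(O)c4c3O[C@H](c3cc(O)c(O)c(O)c3)[C@H](O)C4)[C@H]2O)cc1 | target

Total step count: 9. Longest linear sequence: 9 steps (1 → 18); 5, 9 and 13 are bought.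

**Steps most likely to fail**

Step 4. The addition may show poor facial selectivity at the methide carbon (C4 epimers), or the hindered, strongly stabilised methide may react so slowly that self-aldol reaction of the aldehyde takes over. The fallback sets out from bromide 4 and comes back at lactone 12, with C4 set by a rhodium catalyst instead. Bromide 4 would be converted (n-BuLi, THF, −78 °C; B(OMe)3; aqueous acid) into hexa-O-benzyl-epigallocatechin-8-boronic acid F1. This would be added to 5,7-bis(benzyloxy)coumarin F2 in a Hayashi–Miyaura conjugate arylation (Rh(acac)(C2H4)2, the Segphos antipode that delivers 4R, dioxane/H2O, 60 °C) to give (4R)-5,7-bis(benzyloxy)-4-(hexa-O-benzyl-epigallocatechin-8-yl)chroman-2-one F3. Its potassium enolate (KN(SiMe3)2, THF, −78 °C) would be hydroxylated anti to the C4 aryl group with 2-(phenylsulfonyl)-3-phenyloxaziridine to the 3,4-trans (3R,4R)-3-hydroxy lactone F4. O-Benzylation with benzyl 2,2,2-trichloroacetimidate and catalytic TfOH would return 12.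

Step 3. The doubly ortho-substituted aryllithium may add too slowly to the deactivated, doubly ortho-substituted phenoxide aldehyde, so that protonation or benzylic metalation of the aryllithium wins. The fallback sets out from bromide 4 and comes back at carbinol 8, with the polarity of the two partners exchanged. The aryllithium from 4 would be formylated with DMF to hexa-O-benzyl-epigallocatechin-8-carbaldehyde F5. The bromomagnesium phenoxide of 3,5-bis(benzyloxy)phenol F6 (EtMgBr, toluene) would then be hydroxyalkylated by F5 at its ortho position through the magnesium-templated ortho-hydroxyalkylation of phenoxides, which avoids the para position and gives 8.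

Step 8. The activated oxyphosphonium at the 4-benzyloxybenzylic carbon may ionise before displacement, with loss of stereospecificity at C2, or eliminate to the enol ether. The fallback sets out from lactone 12 and comes back at dimer 17, with the oxygen of ring B introduced only after ring closure. Step 6 would be run with 4-bromophenylmagnesium bromide to give (2R,3R)-2-(benzyloxy)-1-(4-bromophenyl)-3-[2,4-bis(benzyloxy)-6-hydroxyphenyl]-3-(hexa-O-benzyl-epigallocatechin-8-yl)propan-1-one F7, and step 7 would give the (1S,2R,3R)-alcohol F8. The Mitsunobu closure, now at a carbinol that cannot ionise readily, would give the 2-(4-bromophenyl)flavan dimer F9. Palladium-catalysed C–O coupling of F9 with benzyl alcohol (Pd2(dba)3, t-BuBrettPhos, Cs2CO3, toluene, 80 °C) would return 17.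

**Further compounds**
F1 | step 4 | [(2R,3R)-3,5,7-tris(benzyloxy)-2-(3,4,5-tris(benzyloxy)phenyl)chroman-8-yl]boronic acid | OB(O)c1c(OCc3ccccc3)cc(OCc3ccccc3)c2c1O[C@H](c1cc(OCc3ccccc3)c(OCc3ccccc3)c(OCc3ccccc3)c1)[C@H](OCc1ccccc1)C2
F2 | step 4 | 5,7-bis(benzyloxy)coumarin | O=C1C=Cc2c(OCc3ccccc3)cc(OCc3ccccc3)cc2O1
F3 | step 4 | (4R)-5,7-bis(benzyloxy)-4-(hexa-O-benzyl-epigallocatechin-8-yl)chroman-2-one | O=C1Oc2cc(OCc3ccccc3)cc(OCc3ccccc3)c2[C@H](c4c(OCc5ccccc5)cc(OCc5ccccc5)c6c4O[C@H](c4cc(OCc5ccccc5)c(OCc5ccccc5)c(OCc5ccccc5)c4)[C@H](OCc4ccccc4)C6)C1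
F4 | step 4 | (3R,4R)-5,7-bis(benzyloxy)-3-hydroxy-4-(hexa-O-benzyl-epigallocatechin-8-yl)chroman-2-one | O=C1Oc2cc(OCc3ccccc3)cc(OCc3ccccc3)c2[C@H](c4c(OCc5ccccc5)cc(OCc5ccccc5)c6c4O[C@H](c4cc(OCc5ccccc5)c(OCc5ccccc5)c(OCc5ccccc5)c4)[C@H](OCc4ccccc4)C6)[C@H]1O
F5 | step 3 | (2R,3R)-3,5,7-tris(benzyloxy)-2-[3,4,5-tris(benzyloxy)phenyl]chromane-8-carbaldehyde | O=Cc1c(OCc3ccccc3)cc(OCc3ccccc3)c2c1O[C@H](c1cc(OCc3ccccc3)c(OCc3ccccc3)c(OCc3ccccc3)c1)[C@H](OCc1ccccc1)C2
F6 | step 3 | 3,5-bis(benzyloxy)phenol | Oc1cc(OCc2ccccc2)cc(OCc2ccccc2)c1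
F7 | step 8 | (2R,3R)-2-(benzyloxy)-1-(4-bromophenyl)-3-[2,4-bis(benzyloxy)-6-hydroxyphenyl]-3-(hexa-O-benzyl-epigallocatechin-8-yl)propan-1-one | O=C(c1ccc(Br)cc1)[C@H](OCc1ccccc1)[C@@H](c4c(OCc5ccccc5)cc(OCc5ccccc5)c6c4O[C@H](c4cc(OCc5ccccc5)c(OCc5ccccc5)c(OCc5ccccc5)c4)[C@H](OCc4ccccc4)C6)c1c(O)cc(OCc2ccccc2)cc1OCc1ccccc1
F8 | step 8 | (1S,2R,3R)-2-(benzyloxy)-1-(4-bromophenyl)-3-[2,4-bis(benzyloxy)-6-hydroxyphenyl]-3-(hexa-O-benzyl-epigallocatechin-8-yl)propan-1-ol | O[C@@H](c1ccc(Br)cc1)[C@H](OCc1ccccc1)[C@@H](c4c(OCc5ccccc5)cc(OCc5ccccc5)c6c4O[C@H](c4cc(OCc5ccccc5)c(OCc5ccccc5)c(OCc5ccccc5)c4)[C@H](OCc4ccccc4)C6)c1c(O)cc(OCc2ccccc2)cc1OCc1ccccc1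
F9 | step 8 | (2R,3R,4R)-3,5,7-tris(benzyloxy)-2-(4-bromophenyl)-4-(hexa-O-benzyl-epigallocatechin-8-yl)chromane | Brc1ccc(cc1)[C@H]1Oc2cc(OCc3ccccc3)cc(OCc3ccccc3)c2[C@H](c4c(OCc5ccccc5)cc(OCc5ccccc5)c6c4O[C@H](c4cc(OCc5ccccc5)c(OCc5ccccc5)c(OCc5ccccc5)c4)[C@H](OCc4ccccc4)C6)[C@H]1OCc1ccccc1
A1 | direct plan | (2S,3R)-2-(benzyloxy)-3-[4-(benzyloxy)phenyl]-3-hydroxy-N-methoxy-N-methylpropanamide | c1ccccc1COc1ccc(cc1)[C@@H](O)[C@H](OCc1ccccc1)C(=O)N(C)OC
A2 | direct plan | 1-bromo-3,5-bis(benzyloxy)benzene | Brc1cc(OCc2ccccc2)cc(OCc2ccccc2)c1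
A3 | direct plan | (2S,3R)-2-(benzyloxy)-3-[3,5-bis(benzyloxy)phenoxy]-3-[4-(benzyloxy)phenyl]propanal | c1ccccc1COc1ccc(cc1)[C@@H](Oc1cc(OCc2ccccc2)cc(OCc2ccccc2)c1)[C@H](OCc1ccccc1)C=O
A4 | direct plan | (2R,3R)-5,7-bis(benzyloxy)-2-[3,4,5-tris(benzyloxy)phenyl]chroman-3-ol | c1c(OCc3ccccc3)cc(OCc3ccccc3)c2c1O[C@H](c1cc(OCc3ccccc3)c(OCc3ccccc3)c(OCc3ccccc3)c1)[C@H](O)C2
A5 | direct plan | 3,5,7,4'-tetra-O-benzyl-epiafzelechin-(4β→8)-5,7,3',4',5'-penta-O-benzyl-epigallocatechin | c1ccccc1COc1ccc([C@H]2Oc3cc(OCc4ccccc4)cc(OCc4ccccc4)c3[C@H](c3c(OCc4ccccc4)cc(OCc4ccccc4)c4c3O[C@H](c3cc(OCc5ccccc5)c(OCc5ccccc5)c(OCc5ccccc5)c3)[C@H](O)C4)[C@H]2OCc2ccccc2)cc1
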